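2.7 percentage points for each doubling of the time: that is what Sunday's flask gained late in its run, taking product and reacted substrate together. I called this gain per doubling of time G and carried it forward.

| setting | Sunday's | Tuesday's | flask |
|---|---|---|---|
| substrate | 0.050 M | 0.050 M | 0.050 M |
| free enzyme | 0.01 mol% | 0.01 mol% | 0.01 mol% |
| temperature | 25 °C | 10 °C | 25 °C |
| remark | the very flask that is asked about, followed so far | run made earlier |  |
| time |  |  | 1.0 h |

- Sunday's (time / min: product / %, substrate / %): 3.00: 63.9, 37.0; 10.0: 70.2, 28.4; 15.0: 73.0, 28.5; 25.0: 76.1, 25.6; 40.0: 78.3, 22.6; 50.0: 76.3, 22.0; 60.0: 78.3, 20.9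
- Tuesday's (time / min: product / %, substrate / %): 6.00: 42.9, 54.3; 20.0: 54.9, 48.5; 30.0: 55.0, 45.0; 50.0: 57.1, 44.0; 80.0: 57.9, 40.8; 120: 61.6, 38.0

(scatter of a reading: 1 percentage point)

- oak: change nothing and wait 20 min more
- cedar: at 1.0 h add free enzyme, 100 % of the amount charged, then wait 20 min
- birch: at 1.0 h raise the temperature by 20 K, then wait 20 min
- elm: at 1.0 h take out 90 % of the product then present, then wait 20 min

- what is taken out of product is counted as made
- the analysis behind the earlier runs scatters by 1 percentage point, standard deviation
- additions bring no volume worth counting

* product, in percent of the substrate first charged, at 1.0 h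
* what to do for the largest gain in product; "none" if nothing gains more than 2 percentage points (oak / cedar / birch / elm / none)
* product present, with what was taken out counted in, in percent of the substrate first charged, after birch
* product present, with what was taken out counted in, in percent of the substrate first charged, after elm

The neighbour that looks nearly the same is Tuesday's flask, with the same charge at 10 °C instead of 25 °C. Its burst gave 42.9 % by 6.00 min, while Sunday's gave 63.9 % by 3.00 min. Tuesday's then gained 3.4 points per doubling over its last two doublings, which is no less than Sunday's.

A curve closing on a ceiling gains less with each doubling. A steady gain is what a catalyst gives when its working amount falls roughly as one over the time, as in a second-order loss. So I read both flasks as the same creep at different heights, each end being where its dwindling catalyst had got to.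

My reckoning for the flask was about 78.7 % at 1.0 h. Oak should add 1.1 points. Elm takes out product and leaves the catalyst in the flask, so I expected about that much from it. G was read at lower temperatures than birch reaches, so I put no number on birch. Cedar restarts the clock, so the substrate should shrink by the factor of a fresh run's first 20 min, which gives about 94.3 % of product. My choice was cedar.

The forecast read plateaus near 80 % and 65 % instead. It gave 78.5 %, birch 87 %, elm 89 %, and chose elm: “Elm narrowly beats birch.”

The flask gave 78.5 %. The best option was cedar, which added 12 points and reached 90.4 %, while birch stood at 78.5 % and elm at 79.5 %.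

    free enzyme → unfolded enzyme (k = 1.40 × 10⁻⁴ s⁻¹, Ea = 276 kJ mol⁻¹)
    substrate + free enzyme ⇌ complex (K = 4.20 M⁻¹, k = 3.60 × 10⁵ M⁻¹ s⁻¹, Ea = 14.0 kJ mol⁻¹, ΔH = 9.00 kJ mol⁻¹)
    complex ⇌ free enzyme + product (K = 3.60 M, k = 6900 s⁻¹, Ea = 40.0 kJ mol⁻¹, ΔH = −80.0 kJ mol⁻¹)
    2 free enzyme → spent catalyst (k = 64000 M⁻¹ s⁻¹, Ea = 16.0 kJ mol⁻¹)
    (constants at 25 °C)

Oak gained 0.76 points against my 1.1 points. Part of what held the flask at 78.5 % was the loss of two free enzyme to spent catalyst, acting together with the reverse step from complex to substrate and free enzyme. The same run without that loss reached 93.8 %. In a loss by pairs, time and charge enter as a product, so 4.00 times the charge counts as two doublings. G then gave 84.0 % for the neighbour charged with 0.04 mol%, and that flask gave 82.8 %.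

All runs come from a simulation with constants of no real substance; noise was put on by code.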